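The data are simulated for substances that don't exist, and the scatter is random.

At late times the side product should tend to the whole charge in violet, grey, blue and ochre alike. These flasks hold the same charges and, taking one partner (B) per starting material (A), A is the limiting reagent, with 0.050 M against 0.0750 M of B. The question is how far along each flask stands at 1.0 h.

| flask | starting material | partner | remark | time |
|---|---|---|---|---|
| ash | 0.050 M | 0.075 M | run made earlier |  |
| elm | 0.050 M | 0.15 M | run made earlier |  |
| violet | 0.050 M | 0.0750 M (fed, over 40 min) | all else is in the flask from the start; the feed brings no volume worth counting | 1.0 h |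
| grey | 0.050 M (fed, over 40 min) | 0.0750 M | all else is in the flask from the start; the feed brings no volume worth counting | 1.0 h |
| blue | 0.050 M | 0.0750 M | everything together at the start | 1.0 h |
| ochre | 0.050 M | 0.0750 M (fed, over 10 min) | all else is in the flask from the start; the feed brings no volume worth counting | 1.0 h |

| run | time / min | side product / % | triple product / % |
|---|---|---|---|
| ash | 5.00 | 3.7 | 1.1 |
| ash | 8.00 | 9.7 | 0.6 |
| ash | 12.0 | 15.5 | 0.7 |
| ash | 20.0 | 24.5 | 0.9 |
| ash | 40.0 | 42.8 | 0 |
| ash | 60.0 | 53.4 | 0 |
| elm | 2.00 | 3.0 | 0 |
| elm | 4.00 | 7.6 | 0 |
| elm | 6.00 | 12.0 | 1.3 |
| elm | 8.00 | 17.6 | 0 |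
| elm | 10.0 | 21.1 | 0 |
| elm | 12.0 | 23.8 | 0.2 |

(readings scatter by 1 percentage point)

- the flask that comes out highest in amount of side product, in percent of the starting material charged, or "all alike" when all lie within 1.5 percentage points (violet / grey / blue / ochre / all alike)
- side product at the end, in percent of the starting material charged, violet
- side product at the end, in percent of the starting material charged, grey
- side product at the end, in percent of the starting material charged, blue
- side product at the end, in percent of the starting material charged, ochre



Blue has the charges of ash, so it should repeat ash's 53.4% at 60.0 min. Take the rate as κ·A·B, with a and b the fractions of A and B left and Δ = 0.0250 M the excess of B: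

ln(b/a) = κ·Δ·t

Ash's last reading then gives the apparent second-order constant κ, the pace of A with B as read over a whole hour:

κ = 0.216 M⁻¹ min⁻¹

Elm's last reading gives a lower 0.158 M⁻¹ min⁻¹ over 12.0 min, so κ is kept as a reading for hour-long runs.

A fed flask lies between two extremes. With the feed tipped in at the start it is blue. With the feed tipped in at its end, violet and grey have 20.0 min left, and ash read 24.5% there. An even feed lies between: each portion reacts for the time remaining, on average the flask time less half the feed time. The rate is taken as linear in A and in B, so a fed A counts like a fed B:

violet and grey: t = 40.0 min, side product 41.9%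

ochre: t = 55.0 min, side product 50.9%

The forecast names blue as highest, with violet 42%, grey 41%, blue 53.5% and ochre 50.5%; of violet and grey it says: “Each loses about 20 min of effective exposure”.

The flasks give violet 41.9%, grey 41.4%, ochre 51.7% and blue 54.3%, the highest, so the forecast stands. Blue's figure moves by 5 points with partner at 0.0653 M or 0.0857 M, the other amounts and the time held.

    starting material + partner → mono adduct (k = 0.00400 M⁻¹ s⁻¹)
    partner + mono adduct → bis adduct (k = 0.00130 M⁻¹ s⁻¹)
    partner + bis adduct → triple product (k = 0.00310 M⁻¹ s⁻¹)
    partner + triple product → tetra adduct (k = 0.00920 M⁻¹ s⁻¹)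
    mono adduct → side product (k = 0.00620 s⁻¹)

The neighbour of blue holds 0.13 M of partner, the other settings unchanged. The same κ, with its excess 0.0800 M and the full 1.0 h, gives 74.7% of side product. That neighbour gives 74.6%, with 22.4% of the starting material left.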